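The ring is assembled from a four-carbon unit (C6, C1, C2, C3, with the benzoyloxymethyl branch on C1) and a two-carbon unit (C4, C5). The four-carbon unit is a vinyl-substituted dioxolane aldehyde made from diacetone-D-mannose. In a single flask, a chelation-controlled addition of a γ-silyloxyallylstannane to the C3 aldehyde forms C3–C4 and sets both new carbinol centres, and ring-closing metathesis of the two vinyl groups then forms C5=C6 and closes the cyclohexene. The step exploits the C2 oxygen as chelation anchor for the syn,syn C2–C3–C4 triol array and the placement of the C5=C6 alkene between the allylic C4 carbinol and the quaternary C1.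

Key step: step 6

Remark: ring atoms are numbered as in the name of the target (C1 = carbinol carbon carrying CH2OBz, C5=C6 = alkene) and α/β are used as in that name; lactol 2 is an anomeric mixture, of which one anomer is drawn.

Step 1
Reactants: 1 2,3:5,6-di-O-isopropylidene-α-D-mannofuranose
Product: 2 2-C-(hydroxymethyl)-2,3:5,6-di-O-isopropylidene-D-mannofuranose
Conditions: HCHO (37% aq.), K2CO3, MeOH, 65 °C
Reagents that add atoms: formaldehyde, C=O
Why: Crossed aldol (α-hydroxymethylation): the open-chain aldehyde enolises at C2 and formaldehyde should add on the dioxolane face anti to the C3 side chain, the only mode that lets the cis-fused 2,3-acetonide lactol re-form, so the new quaternary centre (C1 of the target) is set by the neighbouring C3 centre.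

Step 2
Reactants: 2 2-C-(hydroxymethyl)-2,3:5,6-di-O-isopropylidene-D-mannofuranose
Product: 3 1,2-dideoxy-3-C-(hydroxymethyl)-3,4:6,7-di-O-isopropylidene-D-manno-hept-1-enitol
Conditions: Ph3PCH3Br, KOtBu (excess), THF, 0 °C to 50 °C
Reagents that add atoms: methyltriphenylphosphonium bromide, C[P+](c1ccccc1)(c1ccccc1)c1ccccc1.[Br-]
Why: Wittig methylenation of the ring-opened hydroxy aldehyde form of the lactol should turn the formyl carbon into the vinyl group (C6 of the target) without touching either acetonide; no stereocentre is formed.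

Step 3
Reactants: 3 1,2-dideoxy-3-C-(hydroxymethyl)-3,4:6,7-di-O-isopropylidene-D-manno-hept-1-enitol
Product: 4 3-C-(benzoyloxymethyl)-1,2-dideoxy-3,4:6,7-di-O-isopropylidene-D-manno-hept-1-enitol
Conditions: BzCl (1.05 equiv), pyridine, CH2Cl2, −20 °C to 0 °C
Reagents that add atoms: benzoyl chloride, O=C(Cl)c1ccccc1
Why: Selective acylation: the primary hydroxyl should be benzoylated at low temperature in preference to the secondary hydroxyl flanked by two dioxolanes; no stereocentre is formed.

Step 4
Reactants: 4 3-C-(benzoyloxymethyl)-1,2-dideoxy-3,4:6,7-di-O-isopropylidene-D-manno-hept-1-enitol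
Product: 5 [(4S,5R)-4-ethenyl-5-formyl-2,2-dimethyl-1,3-dioxolan-4-yl]methyl benzoate
Conditions: H5IO6 (2.5 equiv), EtOAc, 0 °C to rt
Reagents that add atoms: none
Why: Periodic acid should hydrolyse the terminal isopropylidene acetal selectively and cleave the liberated 5,6,7-triol twice (Malaprade glycol cleavage), leaving C5 as the aldehyde (C3 of the target) while the internal acetonide, the benzoate and the alkene survive; no new stereocentre.

Step 5
Reactants: 6 allyl tert-butyldimethylsilyl ether
Product: 7 (Z)-tert-butyldimethyl{[3-(tributylstannyl)prop-1-en-1-yl]oxy}silane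
Conditions: s-BuLi, THF/HMPA, −78 °C; then Bu3SnCl, −78 °C to rt
Reagents that add atoms: tributyltin chloride, CCCC[Sn](Cl)(CCCC)CCCC
Why: Kinetic deprotonation of the allyl silyl ether gives the oxygen-coordinated (Z)-oxyallyl lithium, which should be stannylated at the γ-carbon to the (Z)-γ-silyloxyallylstannane, the low temperature suppressing the retro-Brook silyl shift.

Step 6
Reactants: 5 [(4S,5R)-4-ethenyl-5-formyl-2,2-dimethyl-1,3-dioxolan-4-yl]methyl benzoate; 7 (Z)-tert-butyldimethyl{[3-(tributylstannyl)prop-1-en-1-yl]oxy}silane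
Product: 9 1α-(benzoyloxymethyl)-4β-(tert-butyldimethylsilyloxy)-1β,2β-(isopropylidenedioxy)cyclohex-5-en-3α-ol, via open-chain diene adduct 8 (not isolated)
Conditions: 7 (0.95 equiv), MgBr2·OEt2 (2.5 equiv), CH2Cl2, −25 °C to 0 °C; then Hoveyda–Grubbs second-generation catalyst, [1,3-bis(2,4,6-trimethylphenyl)imidazolidin-2-ylidene]dichloro(2-isopropoxybenzylidene)ruthenium (5 mol %), 40 °C, argon sparge; aq. NaHCO3
Reagents that add atoms: none
Why: MgBr2 ties the formyl oxygen and the dioxolane oxygen on C2 into a five-membered chelate, and stannane 7 adds through an open antiperiplanar SE2' transition state to the chelate face remote from the quaternary C1, forming C3–C4; the Ru alkylidene generated next joins the vinyl group on C4 to the vinyl group on C1, forming C5=C6 with loss of ethene. The closest known reaction types are the chelation-controlled (Cram-chelate) addition of γ-oxygenated allylstannanes to α-alkoxy aldehydes and ring-closing olefin metathesis, run here in one flask. The six-membered carbocycle is closed by ring-closing metathesis of a 1,7-diene whose two vinyl groups are held cis on the dioxolane, so the new alkene is necessarily cis and cyclisation is favoured over oligomerisation. C3 (hydroxyl α, 2,3-syn) is controlled by the C2 stereocentre through the chelate, and C4 (silyloxy β, 3,4-syn) by the open transition state in which the stannane chain lies anti to the aldehyde substituent. The step needs chelate attack to outrun the non-chelated polar Felkin pathway, which the bidentate magnesium halide in a non-coordinating solvent and the bulk of C1 on the blocked face should secure. It also needs a living metathesis catalyst beside magnesium and tin halides, which the phosphine-free Ru carbene should tolerate, provided the enol ether 7 is the limiting reagent so that no Fischer-type carbene forms.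

Step 7
Reactants: 9 1α-(benzoyloxymethyl)-4β-(tert-butyldimethylsilyloxy)-1β,2β-(isopropylidenedioxy)cyclohex-5-en-3α-ol
Product: 10 3α-benzoate of 9
Conditions: BzCl, pyridine, DMAP (cat.), CH2Cl2, 0 °C to rt
Reagents that add atoms: benzoyl chloride, O=C(Cl)c1ccccc1
Why: DMAP-catalysed acylation of the only free hydroxyl should install the C3 benzoate with retention, the trans-disposed silyl ether and the dioxolane being inert.

Step 8
Reactants: 10 3α-benzoate of 9
Product: 11 [(1S,2S,3R,4S)-3-(benzoyloxy)-1,2,4-trihydroxycyclohex-5-en-1-yl]methyl benzoate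
Conditions: TFA/H2O (4:1), 0 °C to rt
Reagents that add atoms: none
Why: Aqueous acid should hydrolyse the isopropylidene acetal and the allylic silyl ether in one operation while the two benzoates stay in place; all four stereocentres are untouched.

Compound list
1 | 2,3:5,6-di-O-isopropylidene-α-D-mannofuranose (diacetone-D-mannose) | O[C@@H]1[C@H]2OC(C)(C)O[C@H]2[C@H](O1)[C@H]1COC(C)(C)O1 | starting material
2 | 2-C-(hydroxymethyl)-2,3:5,6-di-O-isopropylidene-D-mannofuranose (lactol, one anomer drawn) | O[C@@H]1[C@@]2(CO)OC(C)(C)O[C@H]2[C@H](O1)[C@H]1COC(C)(C)O1 | intermediate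
3 | 1,2-dideoxy-3-C-(hydroxymethyl)-3,4:6,7-di-O-isopropylidene-D-manno-hept-1-enitol | C=C[C@@]1(CO)OC(C)(C)O[C@H]1[C@H](O)[C@H]1COC(C)(C)O1 | intermediate
4 | 3-C-(benzoyloxymethyl)-1,2-dideoxy-3,4:6,7-di-O-isopropylidene-D-manno-hept-1-enitol | C=C[C@@]1(COC(=O)c2ccccc2)OC(C)(C)O[C@H]1[C@H](O)[C@H]1COC(C)(C)O1 | intermediate
5 | [(4S,5R)-4-ethenyl-5-formyl-2,2-dimethyl-1,3-dioxolan-4-yl]methyl benzoate (vinyl and formyl cis) | C=C[C@@]1(COC(=O)c2ccccc2)OC(C)(C)O[C@H]1C=O | intermediate
6 | allyl tert-butyldimethylsilyl ether | C=CCO[Si](C)(C)C(C)(C)C | starting material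
7 | (Z)-tert-butyldimethyl{[3-(tributylstannyl)prop-1-en-1-yl]oxy}silane | CCCC[Sn](CCCC)(CCCC)C/C=C\O[Si](C)(C)C(C)(C)C | intermediate
8 | open-chain diene adduct: dioxolane 5 in which CHO has become CH(OH)–CH(OTBS)–CH=CH2, 2,3-syn-3,4-syn in target numbering, present in the flask as its magnesium alkoxide | C=C[C@@]1(COC(=O)c2ccccc2)OC(C)(C)O[C@H]1[C@H](O)[C@@H](O[Si](C)(C)C(C)(C)C)C=C | intermediate (not isolated)
9 | 1α-(benzoyloxymethyl)-4β-(tert-butyldimethylsilyloxy)-1β,2β-(isopropylidenedioxy)cyclohex-5-en-3α-ol | O=C(OC[C@@]12C=C[C@H](O[Si](C)(C)C(C)(C)C)[C@@H](O)[C@@H]1OC(C)(C)O2)c1ccccc1 | intermediate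
10 | 3α-benzoate of 9: 1α-(benzoyloxymethyl)-3α-benzoyloxy-4β-(tert-butyldimethylsilyloxy)-1β,2β-(isopropylidenedioxy)cyclohex-5-ene | O=C(OC[C@@]12C=C[C@H](O[Si](C)(C)C(C)(C)C)[C@@H](OC(=O)c3ccccc3)[C@@H]1OC(C)(C)O2)c1ccccc1 | intermediate
11 | [(1S,2S,3R,4S)-3-(benzoyloxy)-1,2,4-trihydroxycyclohex-5-en-1-yl]methyl benzoate | O=C(OC[C@@]1(O)C=C[C@H](O)[C@@H](OC(=O)c2ccccc2)[C@@H]1O)c1ccccc1 | target

Total step count: 8. Longest linear sequence: 7 steps (steps 1 to 4 and 6 to 8); step 5 prepares the stannane.

Steps most likely to fail

Step 6. The dioxolane oxygen is only a modest donor, so part of the addition may run through the non-chelated polar Felkin rotamer and deliver the C3,C4-bis-epimer, which cannot be corrected later. Magnesium or tin halides, or traces of enol ether 7, may also stop the metathesis catalyst. The fallback takes the C3 centre from D-mannose instead of creating it. It sets out from diol 3, in which both hydroxyls would be benzoylated (BzCl, pyridine, DMAP) to give dibenzoate F1; its secondary benzoate is already the C3 benzoate of the target in the correct configuration. H5IO6 in EtOAc would then cleave only the terminal acetonide and its glycol to α-benzoyloxy aldehyde F2. An ester-tolerant Nozaki–Hiyama–Kishi vinylation (vinyl bromide, CrCl2, cat. NiCl2, DMF) should give vinyl carbinol F3, expected mainly as the Felkin 3,4-anti epimer. Ring-closing metathesis with [1,3-bis(2,4,6-trimethylphenyl)imidazolidin-2-ylidene]dichloro(2-isopropoxybenzylidene)ruthenium would close 4-epi-cyclohexenol F4. Because this carbinol is allylic, its configuration would be corrected by MnO2 oxidation to enone F5 and Luche reduction (NaBH4, CeCl3·7H2O, MeOH, −78 °C), which should give the pseudo-equatorial 4β-alcohol trans to the 3α-benzoate, acetonide alcohol F6. Hydrolysis of the dioxolane (TFA/H2O) returns to the route at 11.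

Step 2. The β-hydroxy aldehyde form of lactol 2 may lose formaldehyde by retro-aldol cleavage under the strongly basic ylide, or the α-quaternary formyl group may olefinate sluggishly. The fallback sets out from 2 and introduces the two alkene carbons under the mild carbonate conditions in which 2 is itself formed. Ohira–Bestmann homologation (dimethyl (1-diazo-2-oxopropyl)phosphonate, K2CO3, MeOH, rt) would give alkyne diol F7, and Lindlar semihydrogenation (H2, Pd/CaCO3 poisoned with Pb(OAc)2, quinoline, EtOAc) returns to the route at 3.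

Step 8. Under aqueous acid the C3 benzoate may migrate to the freshly liberated hydroxyls on C2 or C4, or the allylic C4 carbinol may ionise. The fallback sets out from 10 and removes the two protecting groups in two orthogonal, milder operations. CeCl3·7H2O with oxalic acid in MeCN should cleave only the isopropylidene acetal to give silyl ether diol F8, and HF·pyridine buffered with pyridine in THF then removes the silyl group and returns to the route at 11.

Further compounds
F1 | step 6 | 5-O-benzoyl-3-C-(benzoyloxymethyl)-1,2-dideoxy-3,4:6,7-di-O-isopropylidene-D-manno-hept-1-enitol (dibenzoate) | C=C[C@@]1(COC(=O)c2ccccc2)OC(C)(C)O[C@H]1[C@H](OC(=O)c1ccccc1)[C@H]1COC(C)(C)O1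
F2 | step 6 | α-benzoyloxy aldehyde from glycol cleavage of F1 (formyl carbon = C4 of the target) | C=C[C@@]1(COC(=O)c2ccccc2)OC(C)(C)O[C@H]1[C@H](OC(=O)c1ccccc1)C=O
F3 | step 6 | vinyl carbinol, 3,4-anti epimer drawn | C=C[C@@]1(COC(=O)c2ccccc2)OC(C)(C)O[C@H]1[C@H](OC(=O)c1ccccc1)[C@H](O)C=C
F4 | step 6 | 4-epi-cyclohexenol: 1α-(benzoyloxymethyl)-3α-benzoyloxy-1β,2β-(isopropylidenedioxy)cyclohex-5-en-4α-ol | O=C(OC[C@@]12C=C[C@@H](O)[C@@H](OC(=O)c3ccccc3)[C@@H]1OC(C)(C)O2)c1ccccc1
F5 | step 6 | enone: 4-oxo analogue of F4 | O=C(OC[C@@]12C=CC(=O)[C@@H](OC(=O)c3ccccc3)[C@@H]1OC(C)(C)O2)c1ccccc1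
F6 | step 6 | acetonide alcohol: 1,2-O-isopropylidene derivative of the target | O=C(OC[C@@]12C=C[C@H](O)[C@@H](OC(=O)c3ccccc3)[C@@H]1OC(C)(C)O2)c1ccccc1
F7 | step 2 | alkyne diol: 1,1,2,2-tetradehydro-1,2-dideoxy-3-C-(hydroxymethyl)-3,4:6,7-di-O-isopropylidene-D-manno-heptitol | C#C[C@@]1(CO)OC(C)(C)O[C@H]1[C@H](O)[C@H]1COC(C)(C)O1
F8 | step 8 | silyl ether diol: 4-O-tert-butyldimethylsilyl derivative of the target | O=C(OC[C@@]1(O)C=C[C@H](O[Si](C)(C)C(C)(C)C)[C@@H](OC(=O)c2ccccc2)[C@@H]1O)c1ccccc1
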